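**Retrosynthetic overview**

- Target 17 comes from pentakis-MOM ether 16 by acidolysis. The C5–CH2 bond of the 3-aryl-3-oxopropyl chain comes from aryl bromide 12 and cyclopropanol 15 by palladium homoenolate coupling.
- The C3 aroyl bond comes from Weinreb amide 8 and ArMgBr 11. Amide 8 comes from ester 5 by amidation and exchange of OTs for OMOM.
- The strategy rests on one feature: the dihydrofuran array O1–C2(aryl)–C3(C=O)–C3a is the flavanone array O1–C2–C3–C4(=O)–C4a with C4 pushed out of the ring. Ester 5 therefore comes from (S)-flavanone 4 by oxidative shift of C4a from C4 to C3.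
- Flavanone 4 comes from 6-bromochromone 3 and boronic acid 2 by asymmetric 1,4-addition, which sets C2.
- Ring order: the benzopyranone (ring A plus pyranone) is bought, ring B is attached, the pyranone is contracted to the dihydrofuran, and the two resorcinol rings are added last.

Key step: step 3

Assumption: the (S,S) antipode of the diene ligand is taken to deliver the 2S flavanone, by analogy with additions to cyclic enones. If the first run shows the opposite sense, the (R,R) ligand is used and nothing else changes.

**Route**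

Step 1
Reactants: 1 4-hydroxyphenylboronic acid
Product: 2 [4-(tosyloxy)phenyl]boronic acid
Conditions: TsCl (1.2 equiv), NaOH (aq, 2.5 equiv), THF–H2O, 0 °C → rt; then 1 M HCl to pH 3
Reagents that add atoms: p-toluenesulfonyl chloride, Cc1ccc(cc1)S(=O)(=O)Cl
Why: Schotten–Baumann O-sulfonylation: the phenoxide is the only competent nucleophile toward TsCl, and the boronate formed in base returns as the boronic acid on acidification.

Step 2
Reactants: 2 [4-(tosyloxy)phenyl]boronic acid; 3 6-bromochromone
Product: 4 4-[(2S)-6-bromo-4-oxo-3,4-dihydro-2H-chromen-2-yl]phenyl 4-methylbenzenesulfonate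
Conditions: 2 (2 equiv), [RhCl(C2H4)2]2 (2.5 mol%), (S,S)-2,5-diphenylbicyclo[2.2.2]octa-2,5-diene (5.5 mol%), K3PO4 (aq, 0.5 equiv), toluene–H2O, 40 °C
Reagents that add atoms: none
Why: Rhodium-catalysed asymmetric conjugate addition of an arylboronic acid (Hayashi–Miyaura reaction) to C2 of the chromone; the chiral diene on monovalent rhodium differentiates the enone faces in the aryl insertion and so sets C2 as S, while the aryl bromide and aryl tosylate are inert to the catalyst and the weak base limits reversible opening of the product.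

Step 3
Reactants: 4 4-[(2S)-6-bromo-4-oxo-3,4-dihydro-2H-chromen-2-yl]phenyl 4-methylbenzenesulfonate
Product: 5 methyl (2S,3S)-5-bromo-2-[4-(tosyloxy)phenyl]-2,3-dihydro-1-benzofuran-3-carboxylate (2,3-trans)
Conditions: PhI(OAc)2 (1.3 equiv), conc. H2SO4 (0.5 equiv), HC(OMe)3–MeOH 3:1, 0 °C → rt
Reagents that add atoms: trimethyl orthoformate, COC(OC)OC; methanol, CO
Why: Under H2SO4 the orthoformate converts the C4 ketone into its methyl enol ether, which takes up electrophilic trivalent iodine from PhI(OAc)2 at C3 on the face away from the C2 aryl group while methanol caps C4 as the dimethyl ketal; the C4–C4a bond, antiperiplanar to the C3–I bond, then moves to C3 as iodobenzene leaves, and the dimethoxycarbenium ion left at old C4 loses a methyl group to give the ester. The closest known reaction type is the oxidative ring contraction of flavanones to methyl trans-2-aryl-2,3-dihydrobenzofuran-3-carboxylates with PhI(OAc)2 or Tl(NO3)3 in trimethyl orthoformate, applied here to an enantioenriched 6-bromo-4'-sulfonyloxy substrate. The dihydrofuran ring is closed by contraction of the pyranone through this 1,2-aryl shift (C3–C3a formed, C4–C4a broken), not by cyclisation of an open chain. C3 is the only new stereocentre and is set by the C2 aryl group: iodine enters anti to it and is displaced with inversion by C4a, so the extruded ester carbon ends trans to the aryl group, which is also the more stable arrangement; C2 takes no part in any bond change and should remain S, giving (2S,3S). The step needs migration of ring A carbon C4a to win over the shift of ring B from C2 to C3 (isoflavone) and over loss of the C2 proton (flavone); the electron-poor 4'-tosyloxy ring B is a poor migrating group and disfavours positive charge at C2, the O1 donor ortho to C4a helps the ring A shift, and the ketalising medium keeps C4 tetrahedral so that it can depart as the ester carbon.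

Step 4
Reactants: 5 methyl (2S,3S)-5-bromo-2-[4-(tosyloxy)phenyl]-2,3-dihydro-1-benzofuran-3-carboxylate
Product: 6 (2S,3S)-5-bromo-N-methoxy-N-methyl-2-[4-(tosyloxy)phenyl]-2,3-dihydro-1-benzofuran-3-carboxamide
Conditions: MeNH(OMe)·HCl (3 equiv), AlMe3 (3 equiv), CH2Cl2, 0 → 40 °C; then 1 M HCl
Reagents that add atoms: N,O-dimethylhydroxylamine hydrochloride, CNOC.Cl
Why: Weinreb aminolysis of the ester by the aluminium amide formed from AlMe3 and the amine salt; the reagent is Lewis acidic and not basic, so C3 is not deprotonated and the sulfonate and aryl bromide are untouched.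

Step 5
Reactants: 6 (2S,3S)-5-bromo-N-methoxy-N-methyl-2-[4-(tosyloxy)phenyl]-2,3-dihydro-1-benzofuran-3-carboxamide
Product: 7 (2S,3S)-5-bromo-2-(4-hydroxyphenyl)-N-methoxy-N-methyl-2,3-dihydro-1-benzofuran-3-carboxamide
Conditions: KOH (2 M aq, 4 equiv), 1,4-dioxane, 60 °C; then 1 M HCl to pH 5 at 0 °C
Reagents that add atoms: none
Why: Alkaline hydrolysis of an aryl sulfonate by hydroxide attack at sulfur (S–O cleavage); it is placed at the amide stage because the C3–H of the amide is the least acidic of the route, so C3 should not epimerise, and the alcohol-free medium avoids O-alkylation of the phenoxide by an alkyl tosylate.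

Step 6
Reactants: 7 (2S,3S)-5-bromo-2-(4-hydroxyphenyl)-N-methoxy-N-methyl-2,3-dihydro-1-benzofuran-3-carboxamide
Product: 8 (2S,3S)-5-bromo-N-methoxy-2-[4-(methoxymethoxy)phenyl]-N-methyl-2,3-dihydro-1-benzofuran-3-carboxamide
Conditions: MOMCl (1.5 equiv), iPr2NEt (2 equiv), CH2Cl2, 0 °C → rt
Reagents that add atoms: chloromethyl methyl ether, COCCl
Why: O-alkylation of the phenol (acetal protection) under a hindered amine base gives an ether that tolerates the organomagnesium and carbonate steps and falls off with acid at the end.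

Step 7
Reactants: 9 4-bromoresorcinol
Product: 10 1-bromo-2,4-bis(methoxymethoxy)benzene
Conditions: MOMCl (2.5 equiv), iPr2NEt (3 equiv), CH2Cl2, 0 °C → rt
Reagents that add atoms: chloromethyl methyl ether, COCCl
Why: Double O-alkylation (acetal protection) removes both acidic protons so that the ring can carry a carbon–magnesium bond, and an ortho-OMOM group is too poor a leaving group to allow aryne formation.

Step 8
Reactants: 8 (2S,3S)-5-bromo-N-methoxy-2-[4-(methoxymethoxy)phenyl]-N-methyl-2,3-dihydro-1-benzofuran-3-carboxamide; 10 1-bromo-2,4-bis(methoxymethoxy)benzene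
Product: 12 [(2S,3S)-5-bromo-2-[4-(methoxymethoxy)phenyl]-2,3-dihydro-1-benzofuran-3-yl][2,4-bis(methoxymethoxy)phenyl]methanone, via [2,4-bis(methoxymethoxy)phenyl]magnesium bromide 11 (not isolated)
Conditions: 10 (2.5 equiv), Mg turnings, I2 (cat.), THF, 45 °C; then 8, THF, −20 → 0 °C; sat. aq NH4Cl
Reagents that add atoms: magnesium, [Mg] (stays in intermediate 11 only; none remains in 12)
Why: Weinreb ketone synthesis: magnesium insertion gives ArMgBr 11, which adds once to the amide because the N-methoxy chelate holds the tetrahedral adduct until work-up; the aryl bromide of 8 does not exchange with an aryl Grignard reagent at this temperature, and C3, if transiently enolised, returns to the favoured trans arrangement.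

Step 9
Reactants: 13 methyl 2,4-dihydroxybenzoate
Product: 14 methyl 2,4-bis(methoxymethoxy)benzoate
Conditions: NaH (2.5 equiv), MOMCl (2.5 equiv), DMF, 0 °C → rt
Reagents that add atoms: chloromethyl methyl ether, COCCl
Why: Phenoxide O-alkylation (acetal protection); NaH is used because the 2-OH is hydrogen-bonded to the ester and is sluggish with amine bases.

Step 10
Reactants: 14 methyl 2,4-bis(methoxymethoxy)benzoate
Product: 15 1-[2,4-bis(methoxymethoxy)phenyl]cyclopropan-1-ol
Conditions: EtMgBr (2.8 equiv, slow addition), Ti(OiPr)4 (0.2 equiv), THF–Et2O, 0 °C → rt; sat. aq NH4Cl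
Reagents that add atoms: ethylmagnesium bromide, CC[Mg]Br
Why: Kulinkovich cyclopropanation: the titanacyclopropane formed from EtMgBr and Ti(OiPr)4 acts as a 1,2-dicarbanion equivalent that adds twice to the ester carbonyl to give the 1-arylcyclopropanol, and the MOM ethers are inert.

Step 11
Reactants: 12 [(2S,3S)-5-bromo-2-[4-(methoxymethoxy)phenyl]-2,3-dihydro-1-benzofuran-3-yl][2,4-bis(methoxymethoxy)phenyl]methanone; 15 1-[2,4-bis(methoxymethoxy)phenyl]cyclopropan-1-ol
Product: 16 1-[2,4-bis(methoxymethoxy)phenyl]-3-[(2S,3S)-3-[2,4-bis(methoxymethoxy)benzoyl]-2-[4-(methoxymethoxy)phenyl]-2,3-dihydro-1-benzofuran-5-yl]propan-1-one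
Conditions: 15 (1.5 equiv), Pd(OAc)2 (5 mol%), XPhos (10 mol%), Cs2CO3 (2 equiv), toluene, 80 °C
Reagents that add atoms: none
Why: Palladium-catalysed ring-opening cross-coupling of a cyclopropanol with an aryl bromide: oxidative addition at C5–Br, exchange to the palladium cyclopropoxide, β-carbon elimination to the divalent palladium homoenolate and reductive elimination form the aryl–CH2 bond; no stereocentre is formed, and enolisation at C3 under carbonate can only return the trans isomer because expulsion of O1 from that enolate would be a stereoelectronically poor reverse 5-endo process.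

Step 12
Reactants: 16 1-[2,4-bis(methoxymethoxy)phenyl]-3-[(2S,3S)-3-[2,4-bis(methoxymethoxy)benzoyl]-2-[4-(methoxymethoxy)phenyl]-2,3-dihydro-1-benzofuran-5-yl]propan-1-one
Product: 17 1-(2,4-dihydroxyphenyl)-3-[(2S,3S)-3-(2,4-dihydroxybenzoyl)-2-(4-hydroxyphenyl)-2,3-dihydro-1-benzofuran-5-yl]propan-1-one (CNP0136359.1)
Conditions: 3 M aq HCl, MeOH–THF, 45 °C
Reagents that add atoms: none
Why: Acid-catalysed acetal cleavage removes all five MOM ethers, with methanol trapping the methoxymethyl cation as dimethoxymethane; the ketones and the benzylic ether are left alone, C2 is not touched and C3 can only re-equilibrate to the same trans isomer.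

**Compound list**

1 | 4-hydroxyphenylboronic acid | OB(O)c1ccc(O)cc1 | starting material
2 | [4-(tosyloxy)phenyl]boronic acid | Cc1ccc(cc1)S(=O)(=O)Oc1ccc(cc1)B(O)O | intermediate
3 | 6-bromochromone (6-bromo-4H-chromen-4-one) | O=c1ccoc2ccc(Br)cc12 | starting material
4 | 4-[(2S)-6-bromo-4-oxo-3,4-dihydro-2H-chromen-2-yl]phenyl 4-methylbenzenesulfonate | O=C1C[C@@H](c2ccc(OS(=O)(=O)c3ccc(C)cc3)cc2)Oc2ccc(Br)cc12 | intermediate
5 | methyl (2S,3S)-5-bromo-2-[4-(tosyloxy)phenyl]-2,3-dihydro-1-benzofuran-3-carboxylate | Brc1ccc2c(c1)[C@H](C(=O)OC)[C@@H](c1ccc(OS(=O)(=O)c3ccc(C)cc3)cc1)O2 | intermediate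
6 | (2S,3S)-5-bromo-N-methoxy-N-methyl-2-[4-(tosyloxy)phenyl]-2,3-dihydro-1-benzofuran-3-carboxamide | Brc1ccc2c(c1)[C@H](C(=O)N(C)OC)[C@@H](c1ccc(OS(=O)(=O)c3ccc(C)cc3)cc1)O2 | intermediate
7 | (2S,3S)-5-bromo-2-(4-hydroxyphenyl)-N-methoxy-N-methyl-2,3-dihydro-1-benzofuran-3-carboxamide | Brc1ccc2c(c1)[C@H](C(=O)N(C)OC)[C@@H](c1ccc(O)cc1)O2 | intermediate
8 | (2S,3S)-5-bromo-N-methoxy-2-[4-(methoxymethoxy)phenyl]-N-methyl-2,3-dihydro-1-benzofuran-3-carboxamide | Brc1ccc2c(c1)[C@H](C(=O)N(C)OC)[C@@H](c1ccc(OCOC)cc1)O2 | intermediate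
9 | 4-bromoresorcinol (4-bromobenzene-1,3-diol) | Oc1ccc(Br)c(O)c1 | starting material
10 | 1-bromo-2,4-bis(methoxymethoxy)benzene | COCOc1ccc(Br)c(OCOC)c1 | intermediate
11 | [2,4-bis(methoxymethoxy)phenyl]magnesium bromide | COCOc1ccc([Mg]Br)c(OCOC)c1 | intermediate (not isolated)
12 | [(2S,3S)-5-bromo-2-[4-(methoxymethoxy)phenyl]-2,3-dihydro-1-benzofuran-3-yl][2,4-bis(methoxymethoxy)phenyl]methanone | Brc1ccc2c(c1)[C@H](C(=O)c1ccc(OCOC)cc1OCOC)[C@@H](c1ccc(OCOC)cc1)O2 | intermediate
13 | methyl 2,4-dihydroxybenzoate | COC(=O)c1ccc(O)cc1O | starting material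
14 | methyl 2,4-bis(methoxymethoxy)benzoate | COC(=O)c1ccc(OCOC)cc1OCOC | intermediate
15 | 1-[2,4-bis(methoxymethoxy)phenyl]cyclopropan-1-ol | OC1(CC1)c1ccc(OCOC)cc1OCOC | intermediate
16 | 1-[2,4-bis(methoxymethoxy)phenyl]-3-[(2S,3S)-3-[2,4-bis(methoxymethoxy)benzoyl]-2-[4-(methoxymethoxy)phenyl]-2,3-dihydro-1-benzofuran-5-yl]propan-1-one | O=C(CCc1ccc2c(c1)[C@H](C(=O)c1ccc(OCOC)cc1OCOC)[C@@H](c1ccc(OCOC)cc1)O2)c1ccc(OCOC)cc1OCOC | intermediate
17 | 1-(2,4-dihydroxyphenyl)-3-[(2S,3S)-3-(2,4-dihydroxybenzoyl)-2-(4-hydroxyphenyl)-2,3-dihydro-1-benzofuran-5-yl]propan-1-one | O=C(CCc1ccc2c(c1)[C@H](C(=O)c1ccc(O)cc1O)[C@@H](c1ccc(O)cc1)O2)c1ccc(O)cc1O | target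

**Step count**

Total: 12 steps. Longest linear sequence: 9 steps (steps 1, 2, 3, 4, 5, 6, 8, 11, 12).

**Steps most likely to fail**

Step 3. The iodonium intermediate may lose the C2 proton (dehydrogenation) or let ring B migrate instead of C4a, and the acid may slowly erode the C2 configuration through reversible opening of the pyranone. The fallback is a Wolff ring contraction, which forms the same C3–C3a bond by a carbene-type 1,2-shift. It sets out from 4. LiN(SiMe3)2 and CF3CO2CH2CF3 in THF at −78 °C would give the 3-trifluoroacetyl flavanone F1. Detrifluoroacetylative diazo transfer with MsN3, Et3N and water in MeCN would convert it into the 3-diazoflavanone F2. Irradiation at 365 nm in methanol would expel N2 with shift of C4a from C4 to C3 to give the ketene F3, which methanol traps as ester 5 mixed with its C3 epimer, the cis ester F4. DBU in toluene would equilibrate F4 to the trans ester, so the sequence comes back to the route at 5.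

Step 8. The basic, ortho-substituted aryl Grignard reagent may deprotonate C3 of the hindered α-branched amide instead of adding to it, so that addition stalls. The fallback sets out from 8 and moves the C–C bond formation to an aldehyde. iBu2AlH in THF at −78 °C would reduce the Weinreb amide to the aldehyde F5. ArMgBr 11 would add to this far more electrophilic carbonyl at −78 °C to give the secondary alcohol F6 as a mixture of carbinol epimers. Dess–Martin periodinane with NaHCO3 in CH2Cl2 would oxidise F6 to the ketone, coming back to the route at 12.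

Step 11. The palladium homoenolate may undergo β-hydride elimination (aryl vinyl ketone plus reduced arene) faster than reductive elimination, the cyclopropanol may open under the base before it reaches palladium, and oxidative addition into the electron-rich C5–Br bond may be slow. The fallback sets out from 11 and 12 and uses a Heck reaction of an allylic alcohol in place of the homoenolate coupling. ArMgBr 11 and acrolein in THF at −78 °C would give the allylic alcohol F7. Heating 12 with F7, Pd(OAc)2, Bu4NCl and NaHCO3 in DMF at 90 °C should add the aryl group to the terminal alkene carbon; β-hydride elimination toward the carbinol and tautomerisation then give the saturated β-aryl ketone directly, coming back to the route at 16.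

**Further compounds**

F1 | step 3 | 4-[(2S)-6-bromo-4-oxo-3-(trifluoroacetyl)-3,4-dihydro-2H-chromen-2-yl]phenyl 4-methylbenzenesulfonate (C3 epimers and enol form) | O=C1C(C(=O)C(F)(F)F)[C@@H](c2ccc(OS(=O)(=O)c3ccc(C)cc3)cc2)Oc2ccc(Br)cc12
F2 | step 3 | 4-[(2R)-6-bromo-3-diazo-4-oxo-3,4-dihydro-2H-chromen-2-yl]phenyl 4-methylbenzenesulfonate (C2 arranged in space as in 4; the descriptor changes by priority only) | O=C1C(=[N+]=[N-])[C@@H](c2ccc(OS(=O)(=O)c3ccc(C)cc3)cc2)Oc2ccc(Br)cc12
F3 | step 3 | 4-[(2R)-5-bromo-3-(oxomethylidene)-2,3-dihydro-1-benzofuran-2-yl]phenyl 4-methylbenzenesulfonate (ketene; C2 arranged in space as in 4) | Brc1ccc2c(c1)C(=C=O)[C@@H](c1ccc(OS(=O)(=O)c3ccc(C)cc3)cc1)O2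
F4 | step 3 | methyl (2S,3R)-5-bromo-2-[4-(tosyloxy)phenyl]-2,3-dihydro-1-benzofuran-3-carboxylate (2,3-cis) | Brc1ccc2c(c1)[C@@H](C(=O)OC)[C@@H](c1ccc(OS(=O)(=O)c3ccc(C)cc3)cc1)O2
F5 | step 8 | (2S,3S)-5-bromo-2-[4-(methoxymethoxy)phenyl]-2,3-dihydro-1-benzofuran-3-carbaldehyde | Brc1ccc2c(c1)[C@H](C=O)[C@@H](c1ccc(OCOC)cc1)O2
F6 | step 8 | [2,4-bis(methoxymethoxy)phenyl][5-bromo-2-[4-(methoxymethoxy)phenyl]-2,3-dihydro-1-benzofuran-3-yl]methanol (ring stereocentres arranged as in 8; both carbinol epimers) | Brc1ccc2c(c1)[C@H](C(O)c1ccc(OCOC)cc1OCOC)[C@@H](c1ccc(OCOC)cc1)O2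
F7 | step 11 | 1-[2,4-bis(methoxymethoxy)phenyl]prop-2-en-1-ol (racemic) | C=CC(O)c1ccc(OCOC)cc1OCOC
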